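**Retrosynthetic overview**
1. Target ⇒ cleavage of a side-chain methyl ester and late acylation of the C8 hydroxyl of a bicyclic cis-7,8-diol by orsellinic acid (arene from self-condensation of methyl acetoacetate).
2. Ring A (pyran) ⇒ 6-endo cycloisomerisation of a 3-alkynyl-4-(hydroxymethylidene)cyclohexenone; C1 comes from trimethyl orthoformate (vinylogous Mukaiyama), the acrylate arm from a Sonogashira coupling.
3. Ring B (cyclohexenone carrying the C7 carbinol) ⇒ α-ketol ring expansion of a 1-acetylcyclopent-2-en-1-ol; the siloxy-bearing carbon (future C8) migrates and relays its configuration to C7.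
4. The cyclopentenol ⇒ (R)-4-hydroxycyclopent-2-en-1-one, ethynyltrimethylsilane (addition, then oxidative 1,3-transposition) and ethyl vinyl ether (acetyl anion equivalent).
5. Ring order: five-membered carbocycle (purchased) → ring B by expansion → ring A by cycloisomerisation; the orsellinate arene is built separately.

Assumption: building blocks that deliver skeletal carbons (including ethynyltrimethylsilane, ethyl vinyl ether and trimethyl orthoformate) are numbered as starting materials; silylating agents, bases and oxidants are treated as reagents.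

**Step 1**
Reactants: 1 (R)-4-hydroxycyclopent-2-en-1-one
Product: 2 (R)-4-{[tert-butyl(dimethyl)silyl]oxy}cyclopent-2-en-1-one
Conditions: TBSCl, imidazole, DMAP (cat.), CH2Cl2, 0 °C to rt
Reagents that add atoms: tert-butyldimethylsilyl chloride, CC(C)(C)[Si](C)(C)Cl
Why: Standard silyl ether formation protects the carbinol that becomes C8 against the organolithium and oxidation steps; the stereocentre is untouched.

**Step 2**
Reactants: 2 (R)-4-{[tert-butyl(dimethyl)silyl]oxy}cyclopent-2-en-1-one; 3 ethynyltrimethylsilane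
Product: 5 (4R)-4-{[tert-butyl(dimethyl)silyl]oxy}-1-[(trimethylsilyl)ethynyl]cyclopent-2-en-1-ol (both C1 epimers), via lithium (trimethylsilyl)acetylide 4 (not isolated)
Conditions: 3, n-BuLi, THF, −78 °C; then 2, −78 °C; H2O
Reagents that add atoms: none
Why: 1,2-Addition of a lithium acetylide to the enone carbonyl; the new carbinol centre is erased in step 3, so both epimers converge.

**Step 3**
Reactants: 5 (4R)-4-{[tert-butyl(dimethyl)silyl]oxy}-1-[(trimethylsilyl)ethynyl]cyclopent-2-en-1-ol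
Product: 6 (5R)-5-{[tert-butyl(dimethyl)silyl]oxy}-3-[(trimethylsilyl)ethynyl]cyclopent-2-en-1-one
Conditions: 4-acetamido-2,2,6,6-tetramethyl-1-oxopiperidin-1-ium tetrafluoroborate, MeCN, rt
Reagents that add atoms: none
Why: Oxoammonium-mediated oxidative 1,3-transposition of a tertiary allylic alcohol (Babler–Dauben type) moves the oxygen to C3, so the new carbonyl sits next to the siloxy stereocentre, which is not touched.

**Step 4**
Reactants: 6 (5R)-5-{[tert-butyl(dimethyl)silyl]oxy}-3-[(trimethylsilyl)ethynyl]cyclopent-2-en-1-one; 7 ethyl vinyl ether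
Product: 10 1-[(1S,5R)-5-{[tert-butyl(dimethyl)silyl]oxy}-1-hydroxy-3-[(trimethylsilyl)ethynyl]cyclopent-2-en-1-yl]ethan-1-one, via 1-ethoxyvinyllithium 8 (not isolated), via enol ether adduct 9 (not isolated)
Conditions: 7, t-BuLi, THF, −78 to 0 °C; then 6, −78 °C; then 1 M HCl, THF, 0 °C
Reagents that add atoms: water, O
Why: The acetyl anion equivalent adds 1,2 to the carbonyl anti to the adjacent OTBS group (steric control on the five-membered ring), giving the 1S carbinol with OH cis to OTBS; dilute acid hydrolyses the enol ether to the acetyl group.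

**Step 5**
Reactants: 10 1-[(1S,5R)-5-{[tert-butyl(dimethyl)silyl]oxy}-1-hydroxy-3-[(trimethylsilyl)ethynyl]cyclopent-2-en-1-yl]ethan-1-one
Product: 11 (5R,6R)-5-{[tert-butyl(dimethyl)silyl]oxy}-6-hydroxy-6-methyl-3-[(trimethylsilyl)ethynyl]cyclohex-2-en-1-one
Conditions: Ni(OTf)2 (10 mol %), 2,2′-bipyridine (12 mol %), iPr2NEt (20 mol %), 4 Å MS, ClCH2CH2Cl, 60 °C
Reagents that add atoms: none
Why: Proposed new method: the alkoxide of the tertiary carbinol binds divalent nickel and chelates the acetyl oxygen (O–C–C=O syn-coplanar), the metal-bound oxygen pushes, and ring carbon C5 (an α-siloxy sp3 carbon) migrates suprafacially with retention onto the acetyl carbon, so the 1S carbinol with OH cis to OTBS becomes the 6R tertiary alcohol cis to the 5R siloxy group while ring B and its conjugated enone form; only this shift gives a conjugated enone and α-ketol shifts are reversible, so an alkenyl-shift isomer can drain back to 11; the closest known reaction type is the Lewis-acid or nickel-catalysed α-ketol (acyloin) ring expansion of 1-acylcyclopentanols to 2-hydroxy-2-alkylcyclohexanones (steroid D-homoannulation), not yet shown for 1-acylcyclopent-2-en-1-ols or with chirality relay from a neighbouring siloxy carbon.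

**Step 6**
Reactants: 11 (5R,6R)-5-{[tert-butyl(dimethyl)silyl]oxy}-6-hydroxy-6-methyl-3-[(trimethylsilyl)ethynyl]cyclohex-2-en-1-one; 12 methyl (2E)-3-iodoprop-2-enoate
Product: 14 methyl (2E)-5-[(4R,5R)-5-{[tert-butyl(dimethyl)silyl]oxy}-4-hydroxy-4-methyl-3-oxocyclohex-1-en-1-yl]pent-2-en-4-ynoate, via terminal alkyne 13 (not isolated)
Conditions: CsF, PdCl2(PPh3)2 (3 mol %), CuI (6 mol %), Et3N, THF/MeOH, rt
Reagents that add atoms: none
Why: Fluoride-triggered protodesilylation of the alkynylsilane followed in the same flask by Sonogashira coupling with the (E)-vinyl iodide (alkene geometry retained); the terminal ynenone is consumed as it forms.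

**Step 7**
Reactants: 14 methyl (2E)-5-[(4R,5R)-5-{[tert-butyl(dimethyl)silyl]oxy}-4-hydroxy-4-methyl-3-oxocyclohex-1-en-1-yl]pent-2-en-4-ynoate; 15 trimethyl orthoformate
Product: 17 methyl (2E)-5-[(4R,5R)-5-{[tert-butyl(dimethyl)silyl]oxy}-6-(dimethoxymethyl)-4-methyl-3-oxo-4-[(trimethylsilyl)oxy]cyclohex-1-en-1-yl]pent-2-en-4-ynoate (C6 epimers), via silyl dienol ether 16 (not isolated)
Conditions: TMSOTf, Et3N, CH2Cl2, −78 to 0 °C; pentane filtration; then 15, TMSOTf (10 mol %), CH2Cl2, −78 °C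
Reagents that add atoms: trimethylsilyl trifluoromethanesulfonate, C[Si](C)(C)OS(=O)(=O)C(F)(F)F
Why: Soft enolisation can only take the γ-proton (the α′ carbon is quaternary), and the linear silyl dienol ether attacks the dimethoxycarbenium ion at its γ-terminus (vinylogous Mukaiyama reaction), installing C1 at the aldehyde oxidation level; the new centre becomes sp2 in step 8.

**Step 8**
Reactants: 17 methyl (2E)-5-[(4R,5R)-5-{[tert-butyl(dimethyl)silyl]oxy}-6-(dimethoxymethyl)-4-methyl-3-oxo-4-[(trimethylsilyl)oxy]cyclohex-1-en-1-yl]pent-2-en-4-ynoate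
Product: 19 methyl (2E)-3-[(7R,8R)-7,8-dihydroxy-7-methyl-6-oxo-7,8-dihydro-6H-isochromen-3-yl]prop-2-enoate, via hydroxymethylidene ketone 18 (not isolated)
Conditions: aq. HF, MeCN, 0 °C; NaHCO3; then CuI (10 mol %), iPr2NEt, CH2Cl2, rt
Reagents that add atoms: water, O
Why: HF hydrolyses the acetal and cleaves both silyl ethers; the formyl ketone exists as the acidic hydroxymethylidene tautomer, whose oxygen (deprotonated in preference to the C8 carbinol) adds 6-endo-dig to the alkyne activated by monovalent copper (azaphilone-type cycloisomerisation), closing ring A without touching C7 or C8.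

**Step 9**
Reactants: 20 methyl acetoacetate (two equivalents)
Product: 23 methyl 2,4-dihydroxy-6-methylbenzoate (methyl orsellinate), via acetoacetate dianion 21 (not isolated), via methyl 3,5,7-trioxooctanoate 22 (not isolated)
Conditions: NaH (1 equiv), THF, 0 °C; n-BuLi (0.5 equiv), −78 °C; reflux; 2 M HCl
Reagents that add atoms: none
Why: Biomimetic polyketide assembly: Claisen condensation of the dianion (through C4) on the ester of a second acetoacetate gives the triketo ester, which closes by intramolecular aldol condensation and aromatises.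

**Step 10**
Reactants: 23 methyl 2,4-dihydroxy-6-methylbenzoate
Product: 24 2,4-dihydroxy-6-methylbenzoic acid (orsellinic acid)
Conditions: KOH, H2O, 80 °C; then HCl, 0 °C
Reagents that add atoms: potassium hydroxide, [K+].[OH-]
Why: Saponification of the hindered ester as its phenoxide salt; cold acidification avoids decarboxylation of the free acid.

**Step 11**
Reactants: 19 methyl (2E)-3-[(7R,8R)-7,8-dihydroxy-7-methyl-6-oxo-7,8-dihydro-6H-isochromen-3-yl]prop-2-enoate; 24 2,4-dihydroxy-6-methylbenzoic acid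
Product: 28 (7R,8R)-7-hydroxy-3-[(1E)-3-methoxy-3-oxoprop-1-en-1-yl]-7-methyl-6-oxo-7,8-dihydro-6H-isochromen-8-yl 2,4-dihydroxy-6-methylbenzoate, via tris-silyl orsellinate 25 (not isolated), via silylated aroyl chloride 26 (not isolated), via bis-silyl ester 27 (not isolated)
Conditions: 24, (Me3Si)2NH, 80 °C; (COCl)2, DMF (cat.), CH2Cl2, 0 °C; then 19, Et3N, DMAP, CH2Cl2, 0 °C to rt; aq. citric acid, THF
Reagents that add atoms: none
Why: Transient O-silylation masks the phenols and lets the silyl ester be converted into the acyl chloride; DMAP-catalysed acylation takes the secondary C8 hydroxyl rather than the tertiary C7 hydroxyl with retention at both centres, and the aqueous acid work-up removes the aryl silyl ethers.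

**Step 12**
Reactants: 28 (7R,8R)-7-hydroxy-3-[(1E)-3-methoxy-3-oxoprop-1-en-1-yl]-7-methyl-6-oxo-7,8-dihydro-6H-isochromen-8-yl 2,4-dihydroxy-6-methylbenzoate
Product: 29 (7R,8R)-3-[(1E)-2-carboxyethen-1-yl]-7-hydroxy-7-methyl-6-oxo-7,8-dihydro-6H-isochromen-8-yl 2,4-dihydroxy-6-methylbenzoate
Conditions: Me3SnOH, ClCH2CH2Cl, 70 °C; 0.1 M HCl
Reagents that add atoms: trimethyltin hydroxide, C[Sn](C)(C)O
Why: Mild tin hydroxide ester hydrolysis cleaves the unhindered methyl ester while the di-ortho-substituted aryl ester at C8 and the base-sensitive chromophore are left alone.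

**Compound list**
1 | (R)-4-hydroxycyclopent-2-en-1-one | O[C@@H]1CC(=O)C=C1 | starting material
2 | (R)-4-{[tert-butyl(dimethyl)silyl]oxy}cyclopent-2-en-1-one | CC(C)(C)[Si](C)(C)O[C@@H]1CC(=O)C=C1 | intermediate
3 | ethynyltrimethylsilane | C#C[Si](C)(C)C | starting material
4 | lithium (trimethylsilyl)acetylide | [Li]C#C[Si](C)(C)C | intermediate
5 | (4R)-4-{[tert-butyl(dimethyl)silyl]oxy}-1-[(trimethylsilyl)ethynyl]cyclopent-2-en-1-ol (C1 epimers) | C[Si](C)(C)C#CC1(O)C[C@@H](O[Si](C)(C)C(C)(C)C)C=C1 | intermediate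
6 | (5R)-5-{[tert-butyl(dimethyl)silyl]oxy}-3-[(trimethylsilyl)ethynyl]cyclopent-2-en-1-one | O=C1C=C(C#C[Si](C)(C)C)C[C@H]1O[Si](C)(C)C(C)(C)C | intermediate
7 | ethyl vinyl ether | C=COCC | starting material
8 | 1-ethoxyvinyllithium | C=C([Li])OCC | intermediate
9 | (1S,5R)-5-{[tert-butyl(dimethyl)silyl]oxy}-1-(1-ethoxyethenyl)-3-[(trimethylsilyl)ethynyl]cyclopent-2-en-1-ol | CCOC(=C)[C@]1(O)C=C(C#C[Si](C)(C)C)C[C@H]1O[Si](C)(C)C(C)(C)C | intermediate
10 | 1-[(1S,5R)-5-{[tert-butyl(dimethyl)silyl]oxy}-1-hydroxy-3-[(trimethylsilyl)ethynyl]cyclopent-2-en-1-yl]ethan-1-one | CC(=O)[C@]1(O)C=C(C#C[Si](C)(C)C)C[C@H]1O[Si](C)(C)C(C)(C)C | intermediate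
11 | (5R,6R)-5-{[tert-butyl(dimethyl)silyl]oxy}-6-hydroxy-6-methyl-3-[(trimethylsilyl)ethynyl]cyclohex-2-en-1-one | CC(C)(C)[Si](C)(C)O[C@@H]1CC(C#C[Si](C)(C)C)=CC(=O)[C@]1(C)O | intermediate
12 | methyl (2E)-3-iodoprop-2-enoate | COC(=O)/C=C/I | starting material
13 | (5R,6R)-5-{[tert-butyl(dimethyl)silyl]oxy}-3-ethynyl-6-hydroxy-6-methylcyclohex-2-en-1-one | CC(C)(C)[Si](C)(C)O[C@@H]1CC(C#C)=CC(=O)[C@]1(C)O | intermediate
14 | methyl (2E)-5-[(4R,5R)-5-{[tert-butyl(dimethyl)silyl]oxy}-4-hydroxy-4-methyl-3-oxocyclohex-1-en-1-yl]pent-2-en-4-ynoate | CC(C)(C)[Si](C)(C)O[C@@H]1CC(C#C/C=C/C(=O)OC)=CC(=O)[C@]1(C)O | intermediate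
15 | trimethyl orthoformate | COC(OC)OC | starting material
16 | methyl (2E)-5-[(3R,4R)-3-{[tert-butyl(dimethyl)silyl]oxy}-4-methyl-4,5-bis[(trimethylsilyl)oxy]cyclohexa-1,5-dien-1-yl]pent-2-en-4-ynoate | CC(C)(C)[Si](C)(C)O[C@@H]1C=C(C#C/C=C/C(=O)OC)C=C(O[Si](C)(C)C)[C@]1(C)O[Si](C)(C)C | intermediate
17 | methyl (2E)-5-[(4R,5R)-5-{[tert-butyl(dimethyl)silyl]oxy}-6-(dimethoxymethyl)-4-methyl-3-oxo-4-[(trimethylsilyl)oxy]cyclohex-1-en-1-yl]pent-2-en-4-ynoate (C6 epimers) | CC(C)(C)[Si](C)(C)O[C@@H]1C(C(OC)OC)C(C#C/C=C/C(=O)OC)=CC(=O)[C@]1(C)O[Si](C)(C)C | intermediate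
18 | methyl (2E)-5-[(4R,5R)-6-formyl-4,5-dihydroxy-4-methyl-3-oxocyclohex-1-en-1-yl]pent-2-en-4-ynoate (present mainly as the hydroxymethylidene tautomer) | O[C@@H]1C(C=O)C(C#C/C=C/C(=O)OC)=CC(=O)[C@]1(C)O | intermediate
19 | methyl (2E)-3-[(7R,8R)-7,8-dihydroxy-7-methyl-6-oxo-7,8-dihydro-6H-isochromen-3-yl]prop-2-enoate | O[C@@H]1C2=COC(/C=C/C(=O)OC)=CC2=CC(=O)[C@]1(C)O | intermediate
20 | methyl acetoacetate | CC(=O)CC(=O)OC | starting material
21 | methyl acetoacetate dianion (sodium lithium salt) | [Na+].[Li+].[CH2-]C(=O)[CH-]C(=O)OC | intermediate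
22 | methyl 3,5,7-trioxooctanoate | CC(=O)CC(=O)CC(=O)CC(=O)OC | intermediate
23 | methyl 2,4-dihydroxy-6-methylbenzoate | Cc1cc(O)cc(O)c1C(=O)OC | intermediate
24 | 2,4-dihydroxy-6-methylbenzoic acid | Cc1cc(O)cc(O)c1C(=O)O | intermediate
25 | trimethylsilyl 2-methyl-4,6-bis[(trimethylsilyl)oxy]benzoate | Cc1cc(O[Si](C)(C)C)cc(O[Si](C)(C)C)c1C(=O)O[Si](C)(C)C | intermediate
26 | 2-methyl-4,6-bis[(trimethylsilyl)oxy]benzoyl chloride | Cc1cc(O[Si](C)(C)C)cc(O[Si](C)(C)C)c1C(=O)Cl | intermediate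
27 | (7R,8R)-7-hydroxy-3-[(1E)-3-methoxy-3-oxoprop-1-en-1-yl]-7-methyl-6-oxo-7,8-dihydro-6H-isochromen-8-yl 2-methyl-4,6-bis[(trimethylsilyl)oxy]benzoate | Cc1cc(O[Si](C)(C)C)cc(O[Si](C)(C)C)c1C(=O)O[C@@H]1C2=COC(/C=C/C(=O)OC)=CC2=CC(=O)[C@]1(C)O | intermediate
28 | (7R,8R)-7-hydroxy-3-[(1E)-3-methoxy-3-oxoprop-1-en-1-yl]-7-methyl-6-oxo-7,8-dihydro-6H-isochromen-8-yl 2,4-dihydroxy-6-methylbenzoate | Cc1cc(O)cc(O)c1C(=O)O[C@@H]1C2=COC(/C=C/C(=O)OC)=CC2=CC(=O)[C@]1(C)O | intermediate
29 | (7R,8R)-3-[(1E)-2-carboxyethen-1-yl]-7-hydroxy-7-methyl-6-oxo-7,8-dihydro-6H-isochromen-8-yl 2,4-dihydroxy-6-methylbenzoate | Cc1cc(O)cc(O)c1C(=O)O[C@@H]1C2=COC(/C=C/C(=O)O)=CC2=CC(=O)[C@]1(C)O | target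

**Step count and risks**
Total steps: 12. Longest linear sequence: 10 (steps 1 to 8, then 11 and 12); steps 9 and 10 form the short orsellinate branch.

The three steps most likely to fail are 5, 7 and 11.

Step 5 (the proposed ring expansion) may suffer from migration of the alkenyl carbon instead of the siloxy carbon, or from the wrong C6 epimer. The fallback uses known chemistry only, sets out from 6 and comes back at 11. Conjugate reduction of 6 with [(Ph3P)CuH]6 gives (2R)-2-{[tert-butyl(dimethyl)silyl]oxy}-4-[(trimethylsilyl)ethynyl]cyclopentan-1-one F1 (C4 epimers). Addition of 8 gives (1S,2R)-2-{[tert-butyl(dimethyl)silyl]oxy}-1-(1-ethoxyethenyl)-4-[(trimethylsilyl)ethynyl]cyclopentan-1-ol F2, and dilute HCl turns it into 1-[(1S,2R)-2-{[tert-butyl(dimethyl)silyl]oxy}-1-hydroxy-4-[(trimethylsilyl)ethynyl]cyclopentyl]ethan-1-one F3. The classical Al(OtBu)3-promoted α-ketol ring expansion of this saturated 1-acetylcyclopentanol has no alkenyl competitor; the more substituted carbon migrates through the aluminium chelate to give (2R,3R)-3-{[tert-butyl(dimethyl)silyl]oxy}-2-hydroxy-2-methyl-5-[(trimethylsilyl)ethynyl]cyclohexan-1-one F4. IBX in DMSO at 70 °C dehydrogenates the only enolisable side and returns 11.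

Step 7 (γ-selective vinylogous Mukaiyama formylation) may give α-attack or ionise the allylic silyl ether. The fallback sets out from 11 and comes back at 19. Heating 11 with tert-butoxybis(dimethylamino)methane in toluene gives the γ-aminomethylidene enone (5R,6R)-5-{[tert-butyl(dimethyl)silyl]oxy}-4-[(dimethylamino)methylidene]-6-hydroxy-6-methyl-3-[(trimethylsilyl)ethynyl]cyclohex-2-en-1-one F5. The CsF-mediated Sonogashira coupling with 12 of step 6 then gives methyl (2E)-5-[(4R,5R)-5-{[tert-butyl(dimethyl)silyl]oxy}-6-[(dimethylamino)methylidene]-4-hydroxy-4-methyl-3-oxocyclohex-1-en-1-yl]pent-2-en-4-ynoate F6. Aqueous HF in MeCN hydrolyses the enaminone and removes the silyl ether to give 18, which is cyclised with CuI and iPr2NEt to 19.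

Step 11 (acylation of a hindered secondary alcohol by a di-ortho-substituted aroyl chloride carrying only transient silyl protection) may be slow or unselective. The fallback sets out from 23 and 19 and comes back at 28. MOMCl and NaH convert 23 into methyl 2,4-bis(methoxymethoxy)-6-methylbenzoate F7, and KOH in aqueous MeOH gives 2,4-bis(methoxymethoxy)-6-methylbenzoic acid F8. This stable acid is coupled with 19 by Shiina esterification (2-methyl-6-nitrobenzoic anhydride, DMAP, Et3N), which can be forced and the product purified, to give (7R,8R)-7-hydroxy-3-[(1E)-3-methoxy-3-oxoprop-1-en-1-yl]-7-methyl-6-oxo-7,8-dihydro-6H-isochromen-8-yl 2,4-bis(methoxymethoxy)-6-methylbenzoate F9. TFA in CH2Cl2 at 0 °C removes both MOM groups and returns 28.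

**Further compounds**
F1 | step 5 | (2R)-2-{[tert-butyl(dimethyl)silyl]oxy}-4-[(trimethylsilyl)ethynyl]cyclopentan-1-one | O=C1CC(C#C[Si](C)(C)C)C[C@H]1O[Si](C)(C)C(C)(C)C
F2 | step 5 | (1S,2R)-2-{[tert-butyl(dimethyl)silyl]oxy}-1-(1-ethoxyethenyl)-4-[(trimethylsilyl)ethynyl]cyclopentan-1-ol | CCOC(=C)[C@]1(O)CC(C#C[Si](C)(C)C)C[C@H]1O[Si](C)(C)C(C)(C)C
F3 | step 5 | 1-[(1S,2R)-2-{[tert-butyl(dimethyl)silyl]oxy}-1-hydroxy-4-[(trimethylsilyl)ethynyl]cyclopentyl]ethan-1-one | CC(=O)[C@]1(O)CC(C#C[Si](C)(C)C)C[C@H]1O[Si](C)(C)C(C)(C)C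
F4 | step 5 | (2R,3R)-3-{[tert-butyl(dimethyl)silyl]oxy}-2-hydroxy-2-methyl-5-[(trimethylsilyl)ethynyl]cyclohexan-1-one | CC(C)(C)[Si](C)(C)O[C@@H]1CC(C#C[Si](C)(C)C)CC(=O)[C@]1(C)O
F5 | step 7 | (5R,6R)-5-{[tert-butyl(dimethyl)silyl]oxy}-4-[(dimethylamino)methylidene]-6-hydroxy-6-methyl-3-[(trimethylsilyl)ethynyl]cyclohex-2-en-1-one | CC(C)(C)[Si](C)(C)O[C@@H]1C(=CN(C)C)C(C#C[Si](C)(C)C)=CC(=O)[C@]1(C)O
F6 | step 7 | methyl (2E)-5-[(4R,5R)-5-{[tert-butyl(dimethyl)silyl]oxy}-6-[(dimethylamino)methylidene]-4-hydroxy-4-methyl-3-oxocyclohex-1-en-1-yl]pent-2-en-4-ynoate | CC(C)(C)[Si](C)(C)O[C@@H]1C(=CN(C)C)C(C#C/C=C/C(=O)OC)=CC(=O)[C@]1(C)O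
F7 | step 11 | methyl 2,4-bis(methoxymethoxy)-6-methylbenzoate | COCOc1cc(C)c(C(=O)OC)c(OCOC)c1
F8 | step 11 | 2,4-bis(methoxymethoxy)-6-methylbenzoic acid | COCOc1cc(C)c(C(=O)O)c(OCOC)c1
F9 | step 11 | (7R,8R)-7-hydroxy-3-[(1E)-3-methoxy-3-oxoprop-1-en-1-yl]-7-methyl-6-oxo-7,8-dihydro-6H-isochromen-8-yl 2,4-bis(methoxymethoxy)-6-methylbenzoate | COCOc1cc(C)c(C(=O)O[C@@H]2C3=COC(/C=C/C(=O)OC)=CC3=CC(=O)[C@]2(C)O)c(OCOC)c1
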